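Readings and results were generated by integration with made-up constants, and the scatter is random.

Along the suspected steps, substrate that reacts with coupling partner passes through single product before it can become double product. So substrate, single, double and decomposition product always add up to the charge, and single product stands below what has been converted. That gave me a ceiling, and I needed to know how far each flask had converted.

| flask | substrate | coupling partner | temperature | remark | time |
|---|---|---|---|---|---|
| dusk | 1.5 M | 1.3 equiv | 20 °C | run made earlier |  |
| noon | 0.75 M | 2 equiv | 53 °C | run made earlier |  |
| maple | 1.5 M | 2.00 equiv | 25 °C |  | 6.0 d |
| birch | 1.5 M | 2.00 equiv | 45 °C |  | 6.0 d |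
| larch | 1.5 M | 2.00 equiv | 5 °C |  | 6.0 d |
| cedar | 1.5 M | 2.00 equiv | 65 °C |  | 6.0 d |

dusk run (percent of the substrate charged)

| time / d | single product / % |
|---|---|
| 0.625 | 13 |
| 1.67 | 32 |
| 3.00 | 47 |
| 5.00 | 56 |

noon run (percent of the substrate charged)

| time / h | single product / % |
|---|---|
| 8.00 | 54 |
| 15.0 | 58 |
| 25.0 | 47 |
| 30.0 | 41 |

(scatter of a reading: 2 percentage points)

- the best flask by amount of single product, in percent of the substrate charged; "all alike" if 1.5 percentage points covers them all (maple / birch / larch / cedar / all alike)
- amount of single product at the end, in percent of the substrate charged, maple
- amount of single product at the end, in percent of the substrate charged, birch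
- amount of single product at the end, in percent of the substrate charged, larch
- amount of single product at the end, in percent of the substrate charged, cedar

- the numbers in the tables scatter with a standard deviation of 2 percentage points
- on the list of suspects stand: substrate -> decomposition product; coupling partner + single product -> double product + by-product; substrate + coupling partner -> single product + by-product

I counted turnovers. Dusk had 32% single product at 1.67 d. I read that as converted substrate and took the partner halfway down its fall. Scaled to the 3.00 M of coupling partner in the new flasks, this gave a rate of 0.405 d⁻¹ at 20 °C. Noon's first reading, treated the same way, gave 5.39 d⁻¹ at 53 °C. I let equal temperature steps multiply the rate by equal factors, which put maple at 0.600 d⁻¹, a half-life of 1.16 d. Over 6.0 d that made 3.60 lifetimes.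

The weak link was holding the partner at its charge, since each converted substrate takes some. Averaging the charge with what remains once the substrate has reacted lowered the figure to 2.70. I called this the turnover count: rate times time, the number of substrate lifetimes a flask has had, so that e to its negative is the share of substrate left. For maple that left 6.72% of the substrate, and I committed to a ceiling of 93.3%, less whatever went on to double product. Larch, at 5 °C and with the partner held at charge, counted 0.750.

The forecast chose maple, with 65% for maple, 22% for birch, 35% for larch and 4% for cedar, on the ground that “single product is consumed by the coupling partner”. My larch count meant 52.8% of the substrate converted, more than the forecast's figure for single product in larch.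

The flasks gave maple as best: maple 68.3%, birch 18.5%, larch 32.5%, cedar 0.309%.

    substrate → decomposition product (k = 1.12 × 10⁻⁴ h⁻¹, Ea = 119 kJ mol⁻¹)
    coupling partner + single product → double product + by-product (k = 0.00163 M⁻¹ h⁻¹, Ea = 96.0 kJ mol⁻¹)
    substrate + coupling partner → single product + by-product (k = 0.00934 M⁻¹ h⁻¹, Ea = 76.0 kJ mol⁻¹)
    (constants at 25 °C)

Maple ended with 8.54% substrate, a count of 2.46 against my 2.70, and held 68.3% single product beside 22.7% double product. Larch kept 67% substrate, a count of 0.400, lower than my 0.750. The time given is the main reason for larch's low yield: larch held 32.5% single product at 6.0 d, and left until 60.0 d it held 77.6%.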